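**Retrosynthetic overview**
- The target comes from its bis-TBS ether by buffered fluoride desilylation; ring C (the 2H-pyran) is closed last by an intramolecular Mitsunobu etherification of a (Z)-2-aryl-3-(2-hydroxyaryl)allyl alcohol.
- That Z-diol comes from iBu2AlH reduction of a 3-arylcoumarin, whose lactone ring fixes the alkene geometry.
- Key C3–C4 bond: intermolecular aldol (Perkin–Oglialoro) condensation of 6-hydroxy-2,4-dimethoxy-3-prenylbenzaldehyde with 2,4-dihydroxyphenylacetic acid.
- The aldehyde comes from magnesium-mediated ortho-formylation of symmetric 3,5-dimethoxy-4-prenylphenol, made by lithiation and prenylation of TIPS-protected 3,5-dimethoxyphenol between the two methoxy groups.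
- Ring order: rings A and B are bought as arenes; the lactone ring forms in the aldol step, is opened by reduction, and is re-closed as ring C.

Assumption: the target is achiral (no stereocentre, its one ring alkene has no E/Z freedom), so there is no enantiomer to select and the only geometry to control is the Z-alkene of the open-chain intermediate.

**Step 1**
Reactants: 1 3,5-dimethoxyphenol
Product: 2 (3,5-dimethoxyphenoxy)triisopropylsilane
Conditions: TIPSCl, imidazole, DMF, rt
Reagents that add atoms: triisopropylsilyl chloride CC(C)[Si](Cl)(C(C)C)C(C)C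
Why: Imidazole-promoted O-silylation masks the acidic OH as a bulky, non-coordinating silyl ether that will not direct the lithiation of the next step.

**Step 2**
Reactants: 2 (3,5-dimethoxyphenoxy)triisopropylsilane
Product: 4 [3,5-dimethoxy-4-(3-methylbut-2-enyl)phenoxy]triisopropylsilane, via aryllithium 3 (not isolated)
Conditions: n-BuLi, THF, 0 °C → rt; then CuBr·SMe2 (10 mol %), prenyl bromide, −78 °C → rt
Reagents that add atoms: prenyl bromide CC(C)=CCBr; n-BuLi [Li]CCCC (its Li stays only in intermediate 3)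
Why: Directed ortho-metalation removes the most acidic proton, the one flanked by both methoxy groups, and copper-catalysed SN2 allylation of the aryl anion gives the linear prenyl arene, whose symmetry is easily confirmed by NMR.

**Step 3**
Reactants: 4 [3,5-dimethoxy-4-(3-methylbut-2-enyl)phenoxy]triisopropylsilane
Product: 5 3,5-dimethoxy-4-(3-methylbut-2-enyl)phenol
Conditions: Bu4NF, THF, 0 °C → rt; AcOH quench
Reagents that add atoms: none
Why: Fluoride-mediated desilylation is driven by the Si–F bond and touches neither the methyl ethers nor the prenyl alkene.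

**Step 4**
Reactants: 5 3,5-dimethoxy-4-(3-methylbut-2-enyl)phenol
Product: 7 6-hydroxy-2,4-dimethoxy-3-(3-methylbut-2-enyl)benzaldehyde, via salicyl alcohol 6 (not isolated)
Conditions: MgCl2, Et3N, (CH2O)n, MeCN, reflux; then cold 1 M HCl
Reagents that add atoms: formaldehyde (added as paraformaldehyde) C=O
Why: Casnati–Skattebøl ortho-formylation: the magnesium phenoxide delivers formaldehyde to the ortho carbon and a second formaldehyde oxidises the salicyl alcohol by hydride transfer; the two ortho positions are equivalent, so only one aldehyde can form.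

**Step 5**
Reactants: 7 6-hydroxy-2,4-dimethoxy-3-(3-methylbut-2-enyl)benzaldehyde; 8 2,4-dihydroxyphenylacetic acid
Product: 11 3-(2,4-diacetoxyphenyl)-5,7-dimethoxy-6-(3-methylbut-2-enyl)coumarin, via mixed anhydride 9 (not isolated), via aldol adduct 10 (not isolated)
Conditions: Ac2O, Et3N, 110 °C, 16 h
Reagents that add atoms: acetic anhydride CC(=O)OC(C)=O
Why: Perkin–Oglialoro condensation: Et3N enolises mixed anhydride 9, the enolate adds to the aldehyde of 7 in an intermolecular aldol reaction, and dehydration plus lactonization onto the ortho phenol give the coumarin, which locks ring A cis to the carbonyl carbon.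

**Step 6**
Reactants: 11 3-(2,4-diacetoxyphenyl)-5,7-dimethoxy-6-(3-methylbut-2-enyl)coumarin
Product: 12 3-(2,4-dihydroxyphenyl)-5,7-dimethoxy-6-(3-methylbut-2-enyl)coumarin
Conditions: NH3 (7 M in MeOH), THF, 0 °C → rt; evaporate
Reagents that add atoms: none
Why: Ammonolysis of the two aryl acetates is much faster than attack on the electron-rich conjugated lactone, so only the acetyl groups are removed.

**Step 7**
Reactants: 12 3-(2,4-dihydroxyphenyl)-5,7-dimethoxy-6-(3-methylbut-2-enyl)coumarin
Product: 13 3-[2,4-bis(tert-butyldimethylsilyloxy)phenyl]-5,7-dimethoxy-6-(3-methylbut-2-enyl)coumarin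
Conditions: TBSCl, imidazole, DMF, rt → 40 °C
Reagents that add atoms: tert-butyldimethylsilyl chloride CC(C)(C)[Si](C)(C)Cl
Why: Silyl ether formation protects both ring B phenols with groups that survive hydride reduction and Mitsunobu conditions and are later removed by fluoride without acid.

**Step 8**
Reactants: 13 3-[2,4-bis(tert-butyldimethylsilyloxy)phenyl]-5,7-dimethoxy-6-(3-methylbut-2-enyl)coumarin
Product: 15 (Z)-2-[2,4-bis(tert-butyldimethylsilyloxy)phenyl]-3-[6-hydroxy-2,4-dimethoxy-3-(3-methylbut-2-enyl)phenyl]prop-2-en-1-ol, via lactol 14 (not isolated)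
Conditions: iBu2AlH (4 equiv), CH2Cl2, −78 → 0 °C; aq. KNaC4H4O6
Reagents that add atoms: none
Why: 1,2-Selective lactone reduction with iBu2AlH passes through the lactol, which opens and is reduced again; no bond at the alkene is broken, so the ring-enforced Z geometry (ring A cis to CH2OH) is kept.

**Step 9**
Reactants: 15 (Z)-2-[2,4-bis(tert-butyldimethylsilyloxy)phenyl]-3-[6-hydroxy-2,4-dimethoxy-3-(3-methylbut-2-enyl)phenyl]prop-2-en-1-ol
Product: 17 3-[2,4-bis(tert-butyldimethylsilyloxy)phenyl]-5,7-dimethoxy-6-(3-methylbut-2-enyl)-2H-chromene, via oxyphosphonium zwitterion 16 (not isolated)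
Conditions: PPh3, DIAD, THF, 0 °C → rt
Reagents that add atoms: triphenylphosphine c1ccc(cc1)P(c1ccccc1)c1ccccc1 (its atoms stay only in intermediate 16)
Why: Intramolecular Mitsunobu etherification: the primary allylic alcohol is activated as its oxyphosphonium and displaced by the cis-placed ring A phenoxide in a 6-exo-tet SN2 closure of ring C, the only free phenol in the molecule.

**Step 10**
Reactants: 17 3-[2,4-bis(tert-butyldimethylsilyloxy)phenyl]-5,7-dimethoxy-6-(3-methylbut-2-enyl)-2H-chromene
Product: 18 dehydroglyasperin D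
Conditions: Bu4NF, AcOH (1:1), THF, 0 °C, Ar
Reagents that add atoms: none
Why: Acetic-acid-buffered fluoride desilylation frees both phenols without strong acid, which could cyclise the 2'-hydroxy-isoflav-3-ene to a pterocarpan, and without strongly basic phenoxide that would invite air oxidation.

**Compound list**
1 | 3,5-dimethoxyphenol | COc1cc(O)cc(OC)c1 | starting material
2 | (3,5-dimethoxyphenoxy)triisopropylsilane | COc1cc(OC)cc(O[Si](C(C)C)(C(C)C)C(C)C)c1 | intermediate
3 | [2,6-dimethoxy-4-(triisopropylsilyloxy)phenyl]lithium (forms in the flask) | [Li]c1c(OC)cc(O[Si](C(C)C)(C(C)C)C(C)C)cc1OC | intermediate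
4 | [3,5-dimethoxy-4-(3-methylbut-2-enyl)phenoxy]triisopropylsilane | COc1cc(O[Si](C(C)C)(C(C)C)C(C)C)cc(OC)c1CC=C(C)C | intermediate
5 | 3,5-dimethoxy-4-(3-methylbut-2-enyl)phenol | COc1cc(O)cc(OC)c1CC=C(C)C | intermediate
6 | 2-(hydroxymethyl)-3,5-dimethoxy-4-(3-methylbut-2-enyl)phenol (salicyl alcohol, magnesium-bound in the flask) | COc1cc(O)c(CO)c(OC)c1CC=C(C)C | intermediate
7 | 6-hydroxy-2,4-dimethoxy-3-(3-methylbut-2-enyl)benzaldehyde | COc1cc(O)c(C=O)c(OC)c1CC=C(C)C | intermediate
8 | 2,4-dihydroxyphenylacetic acid | OC(=O)Cc1ccc(O)cc1O | starting material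
9 | acetic 2-(2,4-diacetoxyphenyl)acetic anhydride (forms in the flask) | CC(=O)OC(=O)Cc1ccc(OC(C)=O)cc1OC(C)=O | intermediate
10 | aldol adduct: acetic 2-(2,4-diacetoxyphenyl)-3-hydroxy-3-[6-hydroxy-2,4-dimethoxy-3-(3-methylbut-2-enyl)phenyl]propanoic anhydride (diastereomer mixture, both centres lost on dehydration; forms in the flask, drawn with its hydroxyl groups free) | CC(=O)OC(=O)C(c1ccc(OC(C)=O)cc1OC(C)=O)C(O)c1c(O)cc(OC)c(CC=C(C)C)c1OC | intermediate
11 | 3-(2,4-diacetoxyphenyl)-5,7-dimethoxy-6-(3-methylbut-2-enyl)coumarin | COc1cc2oc(=O)c(-c3ccc(OC(C)=O)cc3OC(C)=O)cc2c(OC)c1CC=C(C)C | intermediate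
12 | 3-(2,4-dihydroxyphenyl)-5,7-dimethoxy-6-(3-methylbut-2-enyl)coumarin | COc1cc2oc(=O)c(-c3ccc(O)cc3O)cc2c(OC)c1CC=C(C)C | intermediate
13 | 3-[2,4-bis(tert-butyldimethylsilyloxy)phenyl]-5,7-dimethoxy-6-(3-methylbut-2-enyl)coumarin | COc1cc2oc(=O)c(-c3ccc(O[Si](C)(C)C(C)(C)C)cc3O[Si](C)(C)C(C)(C)C)cc2c(OC)c1CC=C(C)C | intermediate
14 | 3-[2,4-bis(tert-butyldimethylsilyloxy)phenyl]-5,7-dimethoxy-6-(3-methylbut-2-enyl)-2H-chromen-2-ol (lactol, racemic at C2, aluminium-bound in the flask) | COc1cc2OC(O)C(c3ccc(O[Si](C)(C)C(C)(C)C)cc3O[Si](C)(C)C(C)(C)C)=Cc2c(OC)c1CC=C(C)C | intermediate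
15 | (Z)-2-[2,4-bis(tert-butyldimethylsilyloxy)phenyl]-3-[6-hydroxy-2,4-dimethoxy-3-(3-methylbut-2-enyl)phenyl]prop-2-en-1-ol (ring A cis to CH2OH) | COc1cc(O)c(/C=C(\CO)c2ccc(O[Si](C)(C)C(C)(C)C)cc2O[Si](C)(C)C(C)(C)C)c(OC)c1CC=C(C)C | intermediate
16 | (Z)-oxyphosphonium phenoxide zwitterion of 15 (CH2O–PPh3 cation, ring A phenoxide; forms in the flask) | [O-]c1cc(OC)c(CC=C(C)C)c(OC)c1/C=C(\CO[P+](c1ccccc1)(c1ccccc1)c1ccccc1)c1ccc(O[Si](C)(C)C(C)(C)C)cc1O[Si](C)(C)C(C)(C)C | intermediate
17 | 3-[2,4-bis(tert-butyldimethylsilyloxy)phenyl]-5,7-dimethoxy-6-(3-methylbut-2-enyl)-2H-chromene | COc1cc2c(c(OC)c1CC=C(C)C)C=C(c1ccc(O[Si](C)(C)C(C)(C)C)cc1O[Si](C)(C)C(C)(C)C)CO2 | intermediate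
18 | dehydroglyasperin D, 4-[5,7-dimethoxy-6-(3-methylbut-2-enyl)-2H-chromen-3-yl]benzene-1,3-diol (achiral) | COc1cc2c(c(OC)c1CC=C(C)C)C=C(c1ccc(O)cc1O)CO2 | target

**Totals**
Total step count: 10. Longest linear sequence: 10 steps (1 → 18); acid 8 is bought and enters at step 5.

**Three steps most likely to fail, each with a fallback**

Step 2 (prenylation of the hindered aryl anion: SN2 versus SN2′ attack on prenyl bromide, Wurtz coupling, incomplete lithiation). The fallback sets out from 2 and comes back at 4. Compound 2 is lithiated as before and the anion is quenched with allyl bromide, an electrophile with no regiochemical ambiguity, to give (4-allyl-3,5-dimethoxyphenoxy)triisopropylsilane F1. Olefin cross-metathesis of F1 with excess 2-methylbut-2-ene (second-generation Grubbs catalyst RuCl2(=CHPh)(PCy3)(H2IMes), CH2Cl2, 40 °C) then builds the prenyl terminus and delivers 4.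

Step 5 (Perkin condensation of a hindered, electron-rich aldehyde with a polyhydroxylated acid in hot anhydride). The fallback sets out from 8, uses 7 as partner, and comes back at 12, so that 11 and step 6 are bypassed. Acid 8 is lactonised (cat. TsOH, toluene, Dean–Stark) to 6-hydroxybenzofuran-2(3H)-one F2, whose acidic CH2 needs no anhydride activation. Amine-mediated Knoevenagel-type aldol condensation of F2 with 7 (piperidine, Et3N, EtOH, reflux) gives (Z)-6-hydroxy-3-[6-hydroxy-2,4-dimethoxy-3-(3-methylbut-2-enyl)benzylidene]benzofuran-2(3H)-one F3 together with its E isomer. Under the same basic conditions the ring A phenoxide translactonises both isomers to the more stable coumarin 12.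

Step 8 (one-pot double reduction: stalling at the lactol, conjugate reduction, or silyl loss on warming with excess alane). The fallback sets out from 13 and comes back at 15. Coumarin 13 is reduced with iBu2AlH (1.1 equiv, toluene, −78 °C) and quenched cold so that lactol 14 is isolated. The ring-opened (Z)-hydroxy-enal tautomer of 14 is then reduced under Luche conditions (NaBH4, CeCl3·7H2O, MeOH/THF, 0 °C) to give 15. This sequence makes no compound outside the list (F0).

**Further compounds**
F1 | step 2 | (4-allyl-3,5-dimethoxyphenoxy)triisopropylsilane | COc1cc(O[Si](C(C)C)(C(C)C)C(C)C)cc(OC)c1CC=C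
F2 | step 5 | 6-hydroxybenzofuran-2(3H)-one | O=C1Cc2ccc(O)cc2O1
F3 | step 5 | (Z)-6-hydroxy-3-[6-hydroxy-2,4-dimethoxy-3-(3-methylbut-2-enyl)benzylidene]benzofuran-2(3H)-one | O=C1Oc2cc(O)ccc2/C1=C/c1c(O)cc(OC)c(CC=C(C)C)c1OC
F0 | step 8 | none | none
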